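The route rests on opening both carbocycles of the ent-labdane core at C1–C10 (ring A) and C8–C9 (ring B). The precursor is an acyclic aldehyde–alkene–vinyl ketone whose only stereocentres, C4 and C5, come from a chelate-controlled Ireland–Claisen rearrangement. Under (Bu4N)4W10O32 photocatalysis the C8 acyl radical should close ring B at C9, and the tertiary C10 radical then closes ring A at C1 of the enone, creating the quaternary C10 and the trans-decalin in one operation. The step exploits the 1,6-relationship between C8 (exocyclic methylene carbon, a latent ketone) and the oxygenated C3 across the methyl-bearing ring-fusion carbon C10: C8 serves as acyl radical, the C3 carbonyl as acceptor activator.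

Key step: step 10

Remark: positions are named with labdane numbering (C17 = methylene carbon on C8, C18 = methyl and C19 = oxygenated carbon on C4, C20 = methyl on C10); compounds 1, 2, 4 and 19 are taken as catalogue chemicals.

Step 1
Reactants: 1 diethyl (3-oxobutan-2-yl)phosphonate; 2 3-(bromomethyl)furan
Product: 3 diethyl [5-(furan-3-yl)-3-oxopentan-2-yl]phosphonate
Conditions: NaH (1.1 equiv), THF, 0 °C; n-BuLi (1.05 equiv), 0 °C; then 2, 0 °C → rt; H2O quench
Reagents that add atoms: none
Why: Alkylation of a β-ketophosphonate dianion should occur at the more basic terminal carbon with the reactive furylmethyl bromide, leaving the phosphonate α-carbon for the later olefination.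

Step 2
Reactants: 4 methyl 4,4-dimethoxybutanoate
Product: 5 4,4-dimethoxybutanal
Conditions: iBu2AlH (1.05 equiv), CH2Cl2, −78 °C; aq. KNaC4H4O6
Reagents that add atoms: none
Why: Partial ester reduction with iBu2AlH at −78 °C should stop at the aluminium hemiacetal and release the aldehyde on work-up, with the dimethyl acetal inert.

Step 3
Reactants: 3 diethyl [5-(furan-3-yl)-3-oxopentan-2-yl]phosphonate; 5 4,4-dimethoxybutanal
Product: 6 (4E)-1-(furan-3-yl)-8,8-dimethoxy-4-methyloct-4-en-3-one
Conditions: Ba(OH)2·8H2O (0.6 equiv), THF/H2O (40:1), rt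
Reagents that add atoms: none
Why: Horner–Wadsworth–Emmons olefination of an α-methyl β-ketophosphonate with an aliphatic aldehyde under mild hydroxide activation should give the trisubstituted (E)-enone and tolerate the acetal.

Step 4
Reactants: 6 (4E)-1-(furan-3-yl)-8,8-dimethoxy-4-methyloct-4-en-3-one
Product: 7 (3R,4E)-1-(furan-3-yl)-8,8-dimethoxy-4-methyloct-4-en-3-ol
Conditions: (S)-1-methyl-3,3-diphenyltetrahydro-1H,3H-pyrrolo[1,2-c][1,3,2]oxazaborole (0.2 equiv), catecholborane (1.6 equiv), toluene, −78 °C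
Reagents that add atoms: none
Why: In this Corey–Bakshi–Shibata reduction the α-methylalkenyl group acts as the large ketone substituent, so the (S)-oxazaborolidine should deliver hydride to the face that gives the (R)-carbinol (the future C9), with 1,2-selectivity.

Step 5
Reactants: 7 (3R,4E)-1-(furan-3-yl)-8,8-dimethoxy-4-methyloct-4-en-3-ol
Product: 8 (3R,4E)-1-(furan-3-yl)-8,8-dimethoxy-4-methyloct-4-en-3-yl propanoate
Conditions: (EtCO)2O, Et3N, 4-(dimethylamino)pyridine (cat.), CH2Cl2, 0 °C → rt
Reagents that add atoms: propionic anhydride, CCC(=O)OC(=O)CC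
Why: Nucleophile-catalysed acylation of the secondary allylic alcohol should proceed without touching the stereocentre or the acetal.

Step 6
Reactants: 8 (3R,4E)-1-(furan-3-yl)-8,8-dimethoxy-4-methyloct-4-en-3-yl propanoate
Product: 9 (3R,4E)-1-(furan-3-yl)-8,8-dimethoxy-4-methyloct-4-en-3-yl 3-hydroxy-2-methylpropanoate (both epimers at the acyl α-carbon)
Conditions: LiN(iPr)2 (1.1 equiv), THF, −78 °C; CH2O gas (from cracked paraformaldehyde), −78 °C; AcOH quench at −78 °C
Reagents that add atoms: formaldehyde, C=O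
Why: Aldol addition of the lithium ester enolate to monomeric formaldehyde at −78 °C, where the allyl ester enolate does not yet rearrange, should install the C19 carbon; the new α-centre is planarised again in step 7, so its configuration does not matter.

Step 7
Reactants: 9 (3R,4E)-1-(furan-3-yl)-8,8-dimethoxy-4-methyloct-4-en-3-yl 3-hydroxy-2-methylpropanoate
Product: 12 (2S,3S,4E)-2-({[tert-butyl(dimethyl)silyl]oxy}methyl)-3-(3,3-dimethoxypropyl)-7-(furan-3-yl)-2,4-dimethylhept-4-enoic acid, via bis-silyl ketene acetal 10 (not isolated), via silyl ester 11 (not isolated)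
Conditions: LiN(iPr)2 (2.5 equiv), THF, −78 → −40 °C; tBuMe2SiCl (3 equiv), DMPU, −78 °C → rt → 60 °C; then aq. citric acid, THF, rt
Reagents that add atoms: tert-butyl(chloro)dimethylsilane, CC(C)(C)[Si](C)(C)Cl
Why: In this dianionic Ireland–Claisen rearrangement the lithium alkoxide chelates the enolate oxygen, so the tetrasubstituted ketene acetal should form with CH2O cis to the enolate oxygen, and a chair transition state with the C9 side chain equatorial should relay the (R)-carbinol chirality to C5 (S), set the quaternary C4 (S) and give the (E)-C9=C10 alkene; the silyl ester is cleaved on work-up.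

Step 8
Reactants: 12 (2S,3S,4E)-2-({[tert-butyl(dimethyl)silyl]oxy}methyl)-3-(3,3-dimethoxypropyl)-7-(furan-3-yl)-2,4-dimethylhept-4-enoic acid
Product: 13 (4S,5S,6E)-4-({[tert-butyl(dimethyl)silyl]oxy}methyl)-5-(3,3-dimethoxypropyl)-9-(furan-3-yl)-4,6-dimethylnona-1,6-dien-3-one
Conditions: CH2=CHLi (3 equiv), THF, −78 → 0 °C; inverse quench into cold pH 7 buffer
Reagents that add atoms: vinyllithium, [Li]C=C
Why: Addition of the organolithium to the lithium carboxylate should give a stable geminal dialkoxide that collapses to the vinyl ketone only on quench (ketone synthesis from a carboxylic acid and an organolithium), so no tertiary alcohol is expected.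

Step 9
Reactants: 13 (4S,5S,6E)-4-({[tert-butyl(dimethyl)silyl]oxy}methyl)-5-(3,3-dimethoxypropyl)-9-(furan-3-yl)-4,6-dimethylnona-1,6-dien-3-one
Product: 14 (4S,5S,6E)-4-({[tert-butyl(dimethyl)silyl]oxy}methyl)-9-(furan-3-yl)-4,6-dimethyl-5-(3-oxopropyl)nona-1,6-dien-3-one
Conditions: pyridinium p-toluenesulfonate (0.2 equiv), acetone/H2O (10:1), 40 °C
Reagents that add atoms: water, O
Why: Mild acid-catalysed acetal hydrolysis should unmask the C8 aldehyde while the hindered neopentyl silyl ether, the furan and the enone survive.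

Step 10
Reactants: 14 (4S,5S,6E)-4-({[tert-butyl(dimethyl)silyl]oxy}methyl)-9-(furan-3-yl)-4,6-dimethyl-5-(3-oxopropyl)nona-1,6-dien-3-one
Product: 16 (4S,5S,9S,10R)-19-{[tert-butyl(dimethyl)silyl]oxy}-15,16-epoxy-17-norlabda-13(16),14-diene-3,8-dione, via C9-epimeric dione 15 (not isolated)
Conditions: (Bu4N)4W10O32 (4 mol %), MeCN (0.01 M), 390 nm LED, 20 °C, N2; then NaOMe (0.3 equiv), MeOH, 20 °C
Reagents that add atoms: none
Why: Proposed new method: excited (Bu4N)4W10O32 should abstract the aldehydic hydrogen at C8 (polarity-matched hydrogen atom transfer), the nucleophilic acyl radical adds 6-endo-trig to C9 of the C9=C10 alkene (the C10 methyl disfavours 5-exo attack, and a 5-exo adduct would ring-expand to the same radical), and the tertiary C10 radical then adds 6-endo-trig to C1 of the vinyl ketone, whose α-keto radical takes the hydrogen back from the reduced polyoxometalate. The closest known reactions are the hydroacylation of enones with aldehydes under the same photocatalyst and stannane-mediated acyl radical polyene cascades from selenoesters; a selenoester is not accessible here because selenolates add to the vinyl ketone. Ring B closes first (C8–C9) and ring A second (C1–C10), both in 6-endo mode. C10 is controlled by C5: the ring B radical keeps the bulky C4 substituent equatorial and is attacked on its equatorial face through a chair–chair transition state, so C20 ends axial and the ring fusion trans, as in radical polyene cyclisations; C9 is epimerisable next to the C8 ketone and NaOMe equilibrates it to the equatorial side chain. The step needs the acyl radical to choose the alkene over its own enone, which ring size (six against eight) and high dilution should secure, and the Michael polarity of the enone secures 6-endo over 5-exo in the second closure.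

Step 11
Reactants: 16 (4S,5S,9S,10R)-19-{[tert-butyl(dimethyl)silyl]oxy}-15,16-epoxy-17-norlabda-13(16),14-diene-3,8-dione
Product: 17 (4S,5S,9R,10S)-19-{[tert-butyl(dimethyl)silyl]oxy}-15,16-epoxylabda-8(17),13(16),14-trien-3-one
Conditions: Ph3PCH3Br (1.5 equiv), KOtBu (1.4 equiv), THF, 0 °C; add 16, 0 °C → rt
Reagents that add atoms: methyltriphenylphosphonium bromide, C[P+](c1ccccc1)(c1ccccc1)c1ccccc1.[Br-]
Why: Wittig methylenation should occur at the C8 ketone, which has a single α-branch, while the C3 ketone flanked by the quaternary C4 and its silyloxymethyl group reacts far more slowly; C9 stays in its equatorial, thermodynamic configuration under the basic conditions.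

Step 12
Reactants: 17 (4S,5S,9R,10S)-19-{[tert-butyl(dimethyl)silyl]oxy}-15,16-epoxylabda-8(17),13(16),14-trien-3-one
Product: 18 (3R,4S,5S,9R,10S)-19-{[tert-butyl(dimethyl)silyl]oxy}-15,16-epoxylabda-8(17),13(16),14-trien-3-ol
Conditions: NaBH4, MeOH/CH2Cl2 (1:1), −20 → 0 °C
Reagents that add atoms: none
Why: Hydride reduction of a 4,4-disubstituted 3-ketone in a trans-decalin should occur by axial attack on the face opposite the axial C18 and C20 methyl groups, giving the equatorial (3R) alcohol.

Step 13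
Reactants: 18 (3R,4S,5S,9R,10S)-19-{[tert-butyl(dimethyl)silyl]oxy}-15,16-epoxylabda-8(17),13(16),14-trien-3-ol; 19 angelic acid [(2Z)-2-methylbut-2-enoic acid]
Product: 21 (3R,4S,5S,9R,10S)-19-{[tert-butyl(dimethyl)silyl]oxy}-15,16-epoxylabda-8(17),13(16),14-trien-3-yl (2Z)-2-methylbut-2-enoate, via mixed anhydride 20 (not isolated)
Conditions: 19, 2,4,6-Cl3C6H2COCl, Et3N, toluene, rt; then 18, toluene, 80 °C
Reagents that add atoms: none
Why: Yamaguchi esterification through the mixed 2,4,6-trichlorobenzoic anhydride, run without a nucleophilic catalyst, should transfer the angeloyl group to the equatorial C3 hydroxyl with retention of the (Z)-geometry while the primary hydroxyl stays silylated.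

Step 14
Reactants: 21 (3R,4S,5S,9R,10S)-19-{[tert-butyl(dimethyl)silyl]oxy}-15,16-epoxylabda-8(17),13(16),14-trien-3-yl (2Z)-2-methylbut-2-enoate
Product: 24 (3R,4S,5S,9R,10S,13Z)-19-{[tert-butyl(dimethyl)silyl]oxy}-15,16-dihydroxylabda-8(17),13-dien-3-yl (2Z)-2-methylbut-2-enoate, via endoperoxide 22 (not isolated), via enedial 23 (not isolated)
Conditions: O2, 5,10,15,20-tetraphenylporphyrin (1 mol %), visible light, CH2Cl2, −78 °C; Me2S, −78 → −20 °C; then MeOH, CeCl3·7H2O, NaBH4, −40 → 0 °C
Reagents that add atoms: dioxygen, O=O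
Why: Singlet oxygen should add [4+2] to the electron-rich furan far faster than it reacts with the 1,1-disubstituted alkene or the enoate, Me2S reduces the endoperoxide to the enedial whose (Z)-geometry is fixed by the former ring, and Luche reduction gives the (13Z)-diol without touching the angelate.

Step 15
Reactants: 24 (3R,4S,5S,9R,10S,13Z)-19-{[tert-butyl(dimethyl)silyl]oxy}-15,16-dihydroxylabda-8(17),13-dien-3-yl (2Z)-2-methylbut-2-enoate
Product: 25 (3R,4S,5S,9R,10S,13Z)-15,16,19-trihydroxylabda-8(17),13-dien-3-yl (2Z)-2-methylbut-2-enoate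
Conditions: HF·pyridine, pyridine/THF, 0 °C → rt
Reagents that add atoms: none
Why: Fluoride-mediated desilylation under buffered, weakly acidic conditions should free the C19 hydroxyl without acyl migration or isomerisation of the angelate.

Compound list
1 | diethyl (3-oxobutan-2-yl)phosphonate | CCOP(=O)(OCC)C(C)C(C)=O | starting material
2 | 3-(bromomethyl)furan | BrCc1ccoc1 | starting material
3 | diethyl [5-(furan-3-yl)-3-oxopentan-2-yl]phosphonate | CCOP(=O)(OCC)C(C)C(=O)CCc1ccoc1 | intermediate
4 | methyl 4,4-dimethoxybutanoate | COC(=O)CCC(OC)OC | starting material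
5 | 4,4-dimethoxybutanal | O=CCCC(OC)OC | intermediate
6 | (4E)-1-(furan-3-yl)-8,8-dimethoxy-4-methyloct-4-en-3-one | O=C(CCc1ccoc1)/C(C)=C/CCC(OC)OC | intermediate
7 | (3R,4E)-1-(furan-3-yl)-8,8-dimethoxy-4-methyloct-4-en-3-ol | O[C@H](CCc1ccoc1)/C(C)=C/CCC(OC)OC | intermediate
8 | (3R,4E)-1-(furan-3-yl)-8,8-dimethoxy-4-methyloct-4-en-3-yl propanoate | CCC(=O)O[C@H](CCc1ccoc1)/C(C)=C/CCC(OC)OC | intermediate
9 | (3R,4E)-1-(furan-3-yl)-8,8-dimethoxy-4-methyloct-4-en-3-yl 3-hydroxy-2-methylpropanoate (epimers at the acyl α-carbon) | CC(CO)C(=O)O[C@H](CCc1ccoc1)/C(C)=C/CCC(OC)OC | intermediate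
10 | bis(tert-butyldimethylsilyl) ketene acetal of 9 (CH2OSi cis to OSi) | CC(C)(C)[Si](C)(C)OC/C(C)=C(\O[Si](C)(C)C(C)(C)C)O[C@H](CCc1ccoc1)/C(C)=C/CCC(OC)OC | intermediate
11 | tert-butyldimethylsilyl ester of 12 | CC(C)(C)[Si](C)(C)OC(=O)[C@](C)(CO[Si](C)(C)C(C)(C)C)[C@@H](CCC(OC)OC)/C(C)=C/CCc1ccoc1 | intermediate
12 | (2S,3S,4E)-2-({[tert-butyl(dimethyl)silyl]oxy}methyl)-3-(3,3-dimethoxypropyl)-7-(furan-3-yl)-2,4-dimethylhept-4-enoic acid | OC(=O)[C@](C)(CO[Si](C)(C)C(C)(C)C)[C@@H](CCC(OC)OC)/C(C)=C/CCc1ccoc1 | intermediate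
13 | (4S,5S,6E)-4-({[tert-butyl(dimethyl)silyl]oxy}methyl)-5-(3,3-dimethoxypropyl)-9-(furan-3-yl)-4,6-dimethylnona-1,6-dien-3-one | C=CC(=O)[C@](C)(CO[Si](C)(C)C(C)(C)C)[C@@H](CCC(OC)OC)/C(C)=C/CCc1ccoc1 | intermediate
14 | (4S,5S,6E)-4-({[tert-butyl(dimethyl)silyl]oxy}methyl)-9-(furan-3-yl)-4,6-dimethyl-5-(3-oxopropyl)nona-1,6-dien-3-one | C=CC(=O)[C@](C)(CO[Si](C)(C)C(C)(C)C)[C@@H](CCC=O)/C(C)=C/CCc1ccoc1 | intermediate
15 | (4S,5S,10R)-19-{[tert-butyl(dimethyl)silyl]oxy}-15,16-epoxy-17-norlabda-13(16),14-diene-3,8-dione, mixture of C9 epimers | O=C1CC[C@H]2[C@@](C)(CCC(=O)[C@]2(C)CO[Si](C)(C)C(C)(C)C)C1CCc1ccoc1 | intermediate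
16 | (4S,5S,9S,10R)-19-{[tert-butyl(dimethyl)silyl]oxy}-15,16-epoxy-17-norlabda-13(16),14-diene-3,8-dione | O=C1CC[C@H]2[C@@](C)(CCC(=O)[C@]2(C)CO[Si](C)(C)C(C)(C)C)[C@@H]1CCc1ccoc1 | intermediate
17 | (4S,5S,9R,10S)-19-{[tert-butyl(dimethyl)silyl]oxy}-15,16-epoxylabda-8(17),13(16),14-trien-3-one | C=C1CC[C@H]2[C@@](C)(CCC(=O)[C@]2(C)CO[Si](C)(C)C(C)(C)C)[C@@H]1CCc1ccoc1 | intermediate
18 | (3R,4S,5S,9R,10S)-19-{[tert-butyl(dimethyl)silyl]oxy}-15,16-epoxylabda-8(17),13(16),14-trien-3-ol | C=C1CC[C@H]2[C@@](C)(CC[C@@H](O)[C@]2(C)CO[Si](C)(C)C(C)(C)C)[C@@H]1CCc1ccoc1 | intermediate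
19 | angelic acid, (2Z)-2-methylbut-2-enoic acid | C/C=C(/C)C(=O)O | starting material
20 | (2Z)-2-methylbut-2-enoic 2,4,6-trichlorobenzoic anhydride | C/C=C(/C)C(=O)OC(=O)c1c(Cl)cc(Cl)cc1Cl | intermediate
21 | (3R,4S,5S,9R,10S)-19-{[tert-butyl(dimethyl)silyl]oxy}-15,16-epoxylabda-8(17),13(16),14-trien-3-yl (2Z)-2-methylbut-2-enoate | C=C1CC[C@H]2[C@@](C)(CC[C@@H](OC(=O)/C(C)=C\C)[C@]2(C)CO[Si](C)(C)C(C)(C)C)[C@@H]1CCc1ccoc1 | intermediate
22 | 15,16-epidioxy-15,16-epoxy endoperoxide of 21 (2,3,7-trioxabicyclo[2.2.1]hept-5-ene in place of the furan, bridgehead epimers) | C=C1CC[C@H]2[C@@](C)(CC[C@@H](OC(=O)/C(C)=C\C)[C@]2(C)CO[Si](C)(C)C(C)(C)C)[C@@H]1CCC1=CC3OOC1O3 | intermediate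
23 | (3R,4S,5S,9R,10S,13Z)-19-{[tert-butyl(dimethyl)silyl]oxy}-15,16-dioxolabda-8(17),13-dien-3-yl (2Z)-2-methylbut-2-enoate | C=C1CC[C@H]2[C@@](C)(CC[C@@H](OC(=O)/C(C)=C\C)[C@]2(C)CO[Si](C)(C)C(C)(C)C)[C@@H]1CC/C(C=O)=C/C=O | intermediate
24 | (3R,4S,5S,9R,10S,13Z)-19-{[tert-butyl(dimethyl)silyl]oxy}-15,16-dihydroxylabda-8(17),13-dien-3-yl (2Z)-2-methylbut-2-enoate | C=C1CC[C@H]2[C@@](C)(CC[C@@H](OC(=O)/C(C)=C\C)[C@]2(C)CO[Si](C)(C)C(C)(C)C)[C@@H]1CC/C(=C/CO)CO | intermediate
25 | (3R,4S,5S,9R,10S,13Z)-15,16,19-trihydroxylabda-8(17),13-dien-3-yl (2Z)-2-methylbut-2-enoate | C=C1CC[C@H]2[C@@](C)(CC[C@@H](OC(=O)/C(C)=C\C)[C@]2(C)CO)[C@@H]1CC/C(=C/CO)CO | target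

Total step count: 15. Longest linear sequence: 14 steps (steps 1 and 3 to 15).

Steps most likely to fail

Step 10 (proposed new method). The photocatalytic cascade may stall or leak through hydrogen back-transfer to the C10 radical before ring A closes, hydrogen abstraction at allylic or furfurylic positions, electron-transfer quenching by the furan, or cis ring fusion. The fallback uses known chemistry, sets out from acid 12 and comes back at dione 16. MeNHOMe·HCl with a carbodiimide should give the N-methoxy-N-methyl amide F1. Pyridinium p-toluenesulfonate in wet acetone frees the aldehyde F2. Me2AlCl (CH2Cl2, −78 °C) should promote the intramolecular carbonyl-ene reaction in which C8 bonds to C9 and a C20 hydrogen moves to oxygen, giving the methylenecyclohexanol F3 (ring B with the exocyclic C10 methylene; the C8 and C9 configurations are reset later). CH2=CHMgBr converts the amide into the vinyl ketone F4. Fe(acac)3/PhSiH3 in EtOH at 60 °C (hydrogen-atom-transfer Giese cyclisation) should generate the tertiary C10 radical from the exocyclic alkene and close ring A at C1, giving the hydroxy ketone F5. Dess–Martin oxidation gives the dione mixture 15, and NaOMe equilibration gives 16.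

Step 7. The second deprotonation may be incomplete, or loss of the lithium chelate before silylation may scramble the ketene acetal geometry and erode the C4 configuration. The fallback sets out from alcohol 7 and comes back at acid 12. Heating 7 with 2,2,5-trimethyl-1,3-dioxane-4,6-dione (toluene, 100 °C) should give the malonic half ester F6, and Me3SiCHN2 the mixed malonate F7. LiN(iPr)2/Me3SiCl (THF, −78 °C → rt) should trigger the ester-enolate Claisen rearrangement of the rigid lithium-chelated malonate enolate to the acid ester F8 (same chair, CO2Me now the equatorial chelating arm). LiBH4 reduces the methyl ester in the presence of the carboxylate to the hydroxy acid F9. tBuMe2SiCl/imidazole followed by K2CO3/MeOH gives 12.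

Step 14. The late furan unveiling may suffer from ene oxidation of the exocyclic alkene, isomerisation or cyclisation of the enedial before reduction, or partial reduction. The fallback sets out from alcohol 18 and comes back at target 25. Photo-oxygenation of 18 in the presence of iPr2NEt should give the γ-hydroxybutenolide F10, and iBu2AlH reduces it to the (13Z)-triol F11. tBuMe2SiCl/imidazole silylates the two primary allylic hydroxyls to give the tris-silyl ether F12. The mixed-anhydride angeloylation of step 13 gives the ester F13, and HF·pyridine removes all three silyl groups to give 25.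

Further compounds
F1 | step 10 | N-methoxy-N-methyl amide of acid 12 | CON(C)C(=O)[C@](C)(CO[Si](C)(C)C(C)(C)C)[C@@H](CCC(OC)OC)/C(C)=C/CCc1ccoc1
F2 | step 10 | aldehyde from F1 (3-oxopropyl in place of 3,3-dimethoxypropyl) | CON(C)C(=O)[C@](C)(CO[Si](C)(C)C(C)(C)C)[C@@H](CCC=O)/C(C)=C/CCc1ccoc1
F3 | step 10 | carbonyl-ene product: amide bearing ring B as 3-[2-(furan-3-yl)ethyl]-4-hydroxy-2-methylenecyclohexyl (C8 and C9 epimers) | CON(C)C(=O)[C@](C)(CO[Si](C)(C)C(C)(C)C)[C@H]1CCC(O)C(CCc2ccoc2)C1=C
F4 | step 10 | vinyl ketone from F3 | C=CC(=O)[C@](C)(CO[Si](C)(C)C(C)(C)C)[C@H]1CCC(O)C(CCc2ccoc2)C1=C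
F5 | step 10 | (4S,5S,10R)-19-{[tert-butyl(dimethyl)silyl]oxy}-15,16-epoxy-8-hydroxy-17-norlabda-13(16),14-dien-3-one (C8 and C9 epimers) | OC1CC[C@H]2[C@@](C)(CCC(=O)[C@]2(C)CO[Si](C)(C)C(C)(C)C)C1CCc1ccoc1
F6 | step 7 | (3R,4E)-1-(furan-3-yl)-8,8-dimethoxy-4-methyloct-4-en-3-yl hydrogen 2-methylmalonate | OC(=O)C(C)C(=O)O[C@H](CCc1ccoc1)/C(C)=C/CCC(OC)OC
F7 | step 7 | (3R,4E)-1-(furan-3-yl)-8,8-dimethoxy-4-methyloct-4-en-3-yl methyl 2-methylmalonate | COC(=O)C(C)C(=O)O[C@H](CCc1ccoc1)/C(C)=C/CCC(OC)OC
F8 | step 7 | Claisen acid ester: methyl ester in place of the CH2OSi group of 12 | COC(=O)[C@@](C)(C(=O)O)[C@@H](CCC(OC)OC)/C(C)=C/CCc1ccoc1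
F9 | step 7 | hydroxy acid: 12 without the silyl group | OC(=O)[C@](C)(CO)[C@@H](CCC(OC)OC)/C(C)=C/CCc1ccoc1
F10 | step 14 | γ-hydroxybutenolide from 18 (5-hydroxy-2(5H)-furanone in place of the furan) | C=C1CC[C@H]2[C@@](C)(CC[C@@H](O)[C@]2(C)CO[Si](C)(C)C(C)(C)C)[C@@H]1CCC1=CC(=O)OC1O
F11 | step 14 | (3R,4S,5S,9R,10S,13Z)-19-{[tert-butyl(dimethyl)silyl]oxy}labda-8(17),13-diene-3,15,16-triol | C=C1CC[C@H]2[C@@](C)(CC[C@@H](O)[C@]2(C)CO[Si](C)(C)C(C)(C)C)[C@@H]1CC/C(=C/CO)CO
F12 | step 14 | 15,16,19-tris(tert-butyldimethylsilyl) ether of the tetraol, free C3 hydroxyl | C=C1CC[C@H]2[C@@](C)(CC[C@@H](O)[C@]2(C)CO[Si](C)(C)C(C)(C)C)[C@@H]1CC/C(=C/CO[Si](C)(C)C(C)(C)C)CO[Si](C)(C)C(C)(C)C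
F13 | step 14 | 3-O-angeloyl 15,16,19-tris(tert-butyldimethylsilyl) ether | C=C1CC[C@H]2[C@@](C)(CC[C@@H](OC(=O)/C(C)=C\C)[C@]2(C)CO[Si](C)(C)C(C)(C)C)[C@@H]1CC/C(=C/CO[Si](C)(C)C(C)(C)C)CO[Si](C)(C)C(C)(C)C
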